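(The runs are simulated from invented constants.)

I began from 0.00371 min⁻¹, my mean J slope: the fraction of the charged G that became J per minute, as one straight line from the end of the lag to the last readings of the two runs.

| setting | Saturday's | Thursday's | flask |
|---|---|---|---|
| G | 0.17 M | 0.38 M | 0.25 M |
| L | 110 mM (held) | 110 mM (held) | 110 mM (held) |
| remark | run made earlier | run made earlier |  |
| time |  |  | 40 min |

| run | time / min | J / % | G / % |
|---|---|---|---|
| Saturday's | 4.00 | 0.1 | 98.0 |
| Saturday's | 8.00 | 2.2 | 98.4 |
| Saturday's | 12.0 | 2.6 | 98.1 |
| Saturday's | 15.0 | 3.3 | 94.6 |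
| Saturday's | 20.0 | 7.7 | 88.9 |
| Saturday's | 25.0 | 8.3 | 87.0 |
| Thursday's | 1.50 | 0 | 100.2 |
| Thursday's | 5.00 | 0.8 | 99.6 |
| Thursday's | 8.00 | 1.8 | 98.1 |
| Thursday's | 12.0 | 2.7 | 95.5 |
| Thursday's | 20.0 | 7.5 | 90.8 |
| Thursday's | 25.0 | 7.3 | 87.8 |

(each reading ± 1 percentage point)

- J at 40 min, in percent of the G charged
- concentration of D in solution at 40 min, in percent of saturation

- the numbers in the tables scatter with a standard deviation of 1 percentage point
- at the start none of L is in solution
- D is what L becomes in solution

1. Main step first. I let G react with D held steady, a pseudo-first-order picture in which each G has the same chance per minute. Thursday's run held 2.24 times the G of Saturday's, yet J at 25.0 min stood at 7.3 % and 8.3 %, equal within the scatter. So I used one slope for the new flask, and over 40 min it gave 14.8 %.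

2. Then the dissolving gas. No L was in solution at the start, and Saturday's J was still 0.1 % at 4.00 min. I began the line there, which lowered the number to 13.4 %.

3. Then the rest. By 25.0 min the runs had lost on average 12.6 % of their G, more than the 7.80 % found as J, so G had another outlet or J was moving on. The slope was read at a mean G near 93.7 %, but the line to 40 min runs at a mean near 89.2 %. Counting G's fall and nothing else, I reckoned the line about 0.64 percentage points high, an estimate that left D out of account. I committed to 13.4 % with that warning. The runs held no reading of D, so I reckoned no saturation.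

The forecast gave 14.5 % for J, above my line, and 95 % of saturation for D, adding: “That saturation value is an assumption.”

    D ⇌ Z (K = 22.0, k = 0.0140 min⁻¹)
    L ⇌ D, rate k2*(csat - [D]) (kL = 0.0930 min⁻¹)
    G + D → J (k = 0.100 L mol⁻¹ min⁻¹)
    D + J → E (k = 0.190 L mol⁻¹ min⁻¹)
    J ⇌ Q (K = 0.420, k = 0.360 min⁻¹)

The flask gave J 13.2 %, which was 0.20 points below my line and within the forecast's tolerance. D stood at 69.8 % of saturation, 25 points under the forecast, with [D] at 0.0768 M against a saturation of 110 mM. The same flask read at 15 min tested the slope on a shorter stretch. Starting again at 4.00 min, the line gave 4.08 %, and the flask held 4.41 %.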